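Ring A (C1–C5, C10; labdane numbering) is cut across its C2–C3 and C4–C5 bonds: the C3–C4 edge, with quaternary C4 carrying the C18 methyl and the C19 carboxyl, is the imprint of methacrolein, and C2–C1–C10–C5 that of an (E)-1,3-diene whose C5 substituent is the remaining polyprenyl chain. A catalytic enantioselective Diels–Alder reaction joins them, closing ring A and fixing C4 and C5 in one operation from an achiral trienone made from geranylacetone. The C1=C10 olefin it leaves is the trigger for a biomimetic cationic closure of ring B, which sets C10, C9 and C8; the exocyclic methylene and the side chain follow by olefination, elimination and acylation.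

Key step: step 4

Remark: atoms are numbered as in labdanes (ring A = C1–C5 and C10; ring B = C5–C10; C17 = exocyclic methylene carbon; C18 and C19 = methyl and carboxyl on C4; C20 = methyl on C10), and the facial sense of the oxazaborolidinium catalyst is assigned from its formyl C–H···O binding model.

Step 1
Reactants: 1 (E)-geranylacetone
Product: 2 (5E,9E)-11-hydroxy-6,10-dimethylundeca-5,9-dien-2-one
Conditions: SeO2 (0.3 equiv), t-BuOOH (3 equiv), salicylic acid (0.1 equiv), CH2Cl2, rt
Reagents that add atoms: tert-butyl hydroperoxide, CC(C)(C)OO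
Why: SeO2/t-BuOOH allylic oxidation (ene reaction then [2,3]-sigmatropic shift) should hydroxylate the (E)-methyl group of the terminal, least hindered trisubstituted olefin with retention of the E geometry, the ketone being inert at room temperature.

Step 2
Reactants: 2 (5E,9E)-11-hydroxy-6,10-dimethylundeca-5,9-dien-2-one
Product: 3 (2E,6E)-2,6-dimethyl-10-oxoundeca-2,6-dienal
Conditions: MnO2 (activated, 15 equiv), CH2Cl2, rt
Reagents that add atoms: none
Why: Activated MnO2 oxidation is specific for the allylic alcohol and should stop at the (E)-enal without touching the isolated olefin or the ketone.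

Step 3
Reactants: 3 (2E,6E)-2,6-dimethyl-10-oxoundeca-2,6-dienal; 4 methyltriphenylphosphonium bromide
Product: 5 (5E,9E)-6,10-dimethyldodeca-5,9,11-trien-2-one
Conditions: Ph3PCH3Br, KN(SiMe3)2, THF, 0 °C; then 3 (1.0 equiv), −78 → 0 °C
Reagents that add atoms: methyltriphenylphosphonium bromide (4), C[P+](c1ccccc1)(c1ccccc1)c1ccccc1.[Br-]
Why: Wittig methylenation with one equivalent of Ph3P=CH2 at low temperature should take the enal carbonyl far faster than the methyl ketone and keep the (E)-trisubstituted olefin, giving the (E)-1,3-diene.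

Step 4
Reactants: 5 (5E,9E)-6,10-dimethyldodeca-5,9,11-trien-2-one; 6 methacrolein
Product: 7 (1S,2R)-1,3-dimethyl-2-[(3E)-3-methyl-7-oxooct-3-en-1-yl]cyclohex-3-ene-1-carbaldehyde
Conditions: (S)-B-(o-tolyl)oxazaborolidine of (S)-α,α-diphenylprolinol (20 mol%), Tf2NH (18 mol%), methacrolein (4 equiv), CH2Cl2, −78 → −20 °C
Reagents that add atoms: methacrolein (6), C=C(C)C=O
Why: The step is a Lewis-acid-catalysed, concerted but asynchronous [4+2] cycloaddition between the s-cis diene C2=C1–C10=C5 of 5 and boron-bound s-trans methacrolein, the C2–C3 bond running ahead of the C4–C5 bond. The closest known reaction type is the oxazaborolidinium-catalysed enantioselective Diels–Alder reaction of 2-substituted acroleins with acyclic dienes. Ring A is closed in the [4+2] mode, suprafacially on both partners, so the (E)-geometry of C10=C5 is carried into the C4/C5 relationship. C4 is controlled by the catalyst, whose aryl group shields one face of the coordinated enal so that C5 adds to the Re face of the α-carbon (4S), and C5 by the endo orientation of the complexed formyl group, which places the future C19 cis to the C6 chain (5R). The step needs "ortho" regioselectivity, secured because the C5 alkyl substituent makes unsubstituted C2 the terminus with the larger HOMO coefficient for the β-carbon of the activated enal, and endo selectivity, secured by Lewis-acid complexation of the formyl group. It also needs chemoselectivity, secured because the isolated C8=C9 olefin and the ketone are neither dienes nor activated dienophiles.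

Step 5
Reactants: 7 (1S,2R)-1,3-dimethyl-2-[(3E)-3-methyl-7-oxooct-3-en-1-yl]cyclohex-3-ene-1-carbaldehyde
Product: 8 (1S,2R)-1,3-dimethyl-2-[(3E)-3-methyl-7-oxooct-3-en-1-yl]cyclohex-3-ene-1-carboxylic acid
Conditions: NaClO2, NaH2PO4, 2-methyl-2-butene, t-BuOH/H2O, 0 °C → rt
Reagents that add atoms: sodium chlorite, [Na+].[O-]Cl=O
Why: Pinnick oxidation should convert the hindered, non-epimerisable quaternary aldehyde to the acid, 2-methyl-2-butene scavenging HOCl so that both olefins survive.

Step 6
Reactants: 8 (1S,2R)-1,3-dimethyl-2-[(3E)-3-methyl-7-oxooct-3-en-1-yl]cyclohex-3-ene-1-carboxylic acid; 9 methyl iodide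
Product: 10 methyl (1S,2R)-1,3-dimethyl-2-[(3E)-3-methyl-7-oxooct-3-en-1-yl]cyclohex-3-ene-1-carboxylate
Conditions: MeI, K2CO3, DMF, rt
Reagents that add atoms: methyl iodide (9), CI
Why: SN2 O-alkylation of the carboxylate should esterify the hindered quaternary acid where Fischer esterification would be slow, and K2CO3 is too weak to enolise the ketone.

Step 7
Reactants: 10 methyl (1S,2R)-1,3-dimethyl-2-[(3E)-3-methyl-7-oxooct-3-en-1-yl]cyclohex-3-ene-1-carboxylate
Product: 12 methyl (1S,4aS,5R,6R,8aR)-6-hydroxy-1,4a,6-trimethyl-5-(3-oxobutyl)decahydronaphthalene-1-carboxylate, via tricyclic enol ether 11 (not isolated)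
Conditions: FSO3H (6 equiv), 2-nitropropane, −78 °C; then 1 M HCl, THF, rt
Reagents that add atoms: water, O
Why: In this superacid-mediated biomimetic cation–olefin cyclization (Stork–Eschenmoser type), Markovnikov protonation of C1=C10 gives the C10 cation, which C9 of the (E)-C8=C9 olefin should capture through a chair-like transition state on the α-face (syn to H5, anti to the axial C19 ester; trans ring fusion, C20 β), the C8 cation then being trapped anti by the ketone oxygen (8α-O equatorial, C9 chain equatorial) before aqueous acid opens the enol ether to the ketol.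

Step 8
Reactants: 12 methyl (1S,4aS,5R,6R,8aR)-6-hydroxy-1,4a,6-trimethyl-5-(3-oxobutyl)decahydronaphthalene-1-carboxylate; 13 triethyl phosphonoacetate
Product: 14 methyl (1S,4aS,5R,6R,8aR)-5-[(3E)-5-ethoxy-3-methyl-5-oxopent-3-en-1-yl]-6-hydroxy-1,4a,6-trimethyldecahydronaphthalene-1-carboxylate
Conditions: (EtO)2P(O)CH2CO2Et, NaH, THF, 0 °C → reflux
Reagents that add atoms: triethyl phosphonoacetate (13), CCOC(=O)CP(=O)(OCC)OCC
Why: Horner–Wadsworth–Emmons olefination of the methyl ketone should give the trisubstituted enoate with the thermodynamically preferred (E)-geometry (the minor Z isomer to be removed by chromatography), the tertiary alcohol and the hindered C19 ester being spectators.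

Step 9
Reactants: 14 methyl (1S,4aS,5R,6R,8aR)-5-[(3E)-5-ethoxy-3-methyl-5-oxopent-3-en-1-yl]-6-hydroxy-1,4a,6-trimethyldecahydronaphthalene-1-carboxylate
Product: 15 methyl (1S,4aR,5S,8aR)-5-[(3E)-5-ethoxy-3-methyl-5-oxopent-3-en-1-yl]-1,4a-dimethyl-6-methylidenedecahydronaphthalene-1-carboxylate
Conditions: SOCl2, pyridine, CH2Cl2, −78 → 0 °C
Reagents that add atoms: none
Why: In this E2 dehydration through the chlorosulfite, the equatorial 8α-C–O bond of the rigid trans-decalin is antiperiplanar only to C–H bonds of the C17 methyl group, so elimination should give the exocyclic C8=C17 olefin, as in the dehydration of 8α-hydroxylabdanes.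

Step 10
Reactants: 15 methyl (1S,4aR,5S,8aR)-5-[(3E)-5-ethoxy-3-methyl-5-oxopent-3-en-1-yl]-1,4a-dimethyl-6-methylidenedecahydronaphthalene-1-carboxylate
Product: 16 methyl (1S,4aR,5S,8aR)-5-[(3E)-5-hydroxy-3-methylpent-3-en-1-yl]-1,4a-dimethyl-6-methylidenedecahydronaphthalene-1-carboxylate (methyl isocupressate)
Conditions: i-Bu2AlH (2.2 equiv), CH2Cl2, −78 °C; aq. potassium sodium tartrate
Reagents that add atoms: none
Why: DIBAL-H 1,2-reduction of the unhindered conjugated ethyl ester should give the (E)-allylic alcohol, while the axial neopentyl C19 methyl ester, shielded by the syn-axial C20 methyl, is not attacked at −78 °C.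

Step 11
Reactants: 16 methyl isocupressate; 17 palmitoyl chloride
Product: 18 methyl (1S,4aR,5S,8aR)-5-[(3E)-5-(hexadecanoyloxy)-3-methylpent-3-en-1-yl]-1,4a-dimethyl-6-methylidenedecahydronaphthalene-1-carboxylate (target)
Conditions: C15H31COCl, pyridine, DMAP (cat.), CH2Cl2, 0 °C → rt
Reagents that add atoms: palmitoyl chloride (17), CCCCCCCCCCCCCCCC(=O)Cl
Why: DMAP-catalysed O-acylation (nucleophilic acyl substitution) of the only free hydroxyl, a primary allylic alcohol, should give the target without touching any stereocentre.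

Compound list
1 | (E)-geranylacetone, (5E)-6,10-dimethylundeca-5,9-dien-2-one | CC(C)=CCC/C(C)=C/CCC(C)=O | starting material
2 | (5E,9E)-11-hydroxy-6,10-dimethylundeca-5,9-dien-2-one | OC/C(C)=C/CC/C(C)=C/CCC(C)=O | intermediate
3 | (2E,6E)-2,6-dimethyl-10-oxoundeca-2,6-dienal | O=C/C(C)=C/CC/C(C)=C/CCC(C)=O | intermediate
4 | methyltriphenylphosphonium bromide | C[P+](c1ccccc1)(c1ccccc1)c1ccccc1.[Br-] | starting material
5 | (5E,9E)-6,10-dimethyldodeca-5,9,11-trien-2-one | C=C/C(C)=C/CC/C(C)=C/CCC(C)=O | intermediate
6 | methacrolein | C=C(C)C=O | starting material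
7 | (1S,2R)-1,3-dimethyl-2-[(3E)-3-methyl-7-oxooct-3-en-1-yl]cyclohex-3-ene-1-carbaldehyde | O=C[C@@]1(C)CCC=C(C)[C@H]1CC/C(C)=C/CCC(C)=O | intermediate
8 | (1S,2R)-1,3-dimethyl-2-[(3E)-3-methyl-7-oxooct-3-en-1-yl]cyclohex-3-ene-1-carboxylic acid | OC(=O)[C@@]1(C)CCC=C(C)[C@H]1CC/C(C)=C/CCC(C)=O | intermediate
9 | methyl iodide | CI | starting material
10 | methyl (1S,2R)-1,3-dimethyl-2-[(3E)-3-methyl-7-oxooct-3-en-1-yl]cyclohex-3-ene-1-carboxylate | COC(=O)[C@@]1(C)CCC=C(C)[C@H]1CC/C(C)=C/CCC(C)=O | intermediate
11 | tricyclic enol ether, methyl 8α,13-epoxy-14,15-dinorlabd-12-en-19-oate | O1[C@]2(C)CC[C@@H]3[C@](C)(CCC[C@]3(C)C(=O)OC)[C@H]2CC=C1C | intermediate (not isolated)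
12 | methyl (1S,4aS,5R,6R,8aR)-6-hydroxy-1,4a,6-trimethyl-5-(3-oxobutyl)decahydronaphthalene-1-carboxylate | O[C@]1(C)CC[C@@H]2[C@](C)(CCC[C@]2(C)C(=O)OC)[C@H]1CCC(C)=O | intermediate
13 | triethyl phosphonoacetate | CCOC(=O)CP(=O)(OCC)OCC | starting material
14 | methyl (1S,4aS,5R,6R,8aR)-5-[(3E)-5-ethoxy-3-methyl-5-oxopent-3-en-1-yl]-6-hydroxy-1,4a,6-trimethyldecahydronaphthalene-1-carboxylate | O[C@]1(C)CC[C@@H]2[C@](C)(CCC[C@]2(C)C(=O)OC)[C@H]1CC/C(C)=C/C(=O)OCC | intermediate
15 | methyl (1S,4aR,5S,8aR)-5-[(3E)-5-ethoxy-3-methyl-5-oxopent-3-en-1-yl]-1,4a-dimethyl-6-methylidenedecahydronaphthalene-1-carboxylate | C=C1CC[C@@H]2[C@](C)(CCC[C@]2(C)C(=O)OC)[C@H]1CC/C(C)=C/C(=O)OCC | intermediate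
16 | methyl isocupressate, methyl (1S,4aR,5S,8aR)-5-[(3E)-5-hydroxy-3-methylpent-3-en-1-yl]-1,4a-dimethyl-6-methylidenedecahydronaphthalene-1-carboxylate | C=C1CC[C@@H]2[C@](C)(CCC[C@]2(C)C(=O)OC)[C@H]1CC/C(C)=C/CO | intermediate
17 | palmitoyl chloride | CCCCCCCCCCCCCCCC(=O)Cl | starting material
18 | methyl (1S,4aR,5S,8aR)-5-[(3E)-5-(hexadecanoyloxy)-3-methylpent-3-en-1-yl]-1,4a-dimethyl-6-methylidenedecahydronaphthalene-1-carboxylate | C=C1CC[C@@H]2[C@](C)(CCC[C@]2(C)C(=O)OC)[C@H]1CC/C(C)=C/COC(=O)CCCCCCCCCCCCCCC | target

Total step count: 11. Longest linear sequence: 11 steps (from 1).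

Steps most likely to fail

Step 7 (closure of ring B). Protonation may not be confined to the C1=C10 olefin. Protonation of C8=C9, with capture of that cation by the ketone or by the ring olefin, would give monocyclic or bridged material. Capture of the C10 cation on the wrong face would give a cis-fused decalin. The fallback sets out from 8 and comes back at 12, and generates the C10 cation from a leaving group instead of by protonation. Acid 8 undergoes iodolactonisation (I2, NaHCO3, MeCN/H2O, 0 °C), which only the C1=C10 olefin can undergo because it alone lies within reach of the C19 carboxylate, to give the iodolactone F1. Radical deiodination (Bu3SnH, AIBN, benzene, 80 °C) gives the C19→C10 γ-lactone F2. SnCl4 (CH2Cl2, −78 °C, no protic acid) then ionises the tertiary C10–O bond. The departing β-face carboxylate steers C9 to the α-face, the ketone traps the C8 cation, and aqueous acid work-up gives the hydroxy keto acid F3. Methylation (MeI, K2CO3, DMF) returns it to 12.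

Step 4 (Diels–Alder reaction). Facial selectivity may erode, or the reaction may stall through binding of the ketone of 5 to the boron catalyst. The fallback sets out from 5 and 6 and comes back at 8. The cycloaddition is run with an achiral Lewis acid (BF3·OEt2, CH2Cl2, −78 °C), which should keep the regio- and endo-selectivity and gives 7 together with its mirror image, the ent-aldehyde F4. Pinnick oxidation as in step 5 gives 8 together with the ent-acid F5. Classical resolution by crystallisation with 1-phenylethylamine (whichever enantiomer crystallises with the required acid) gives the ammonium salt F6 of 8, and acidification (1 M HCl) releases 8.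

Step 9 (dehydration). Ionisation of the tertiary chlorosulfite (E1 pathway) would cost regiocontrol and give endocyclic olefins. The fallback sets out from 14 and comes back at 15. The elimination is run without regard to regiochemistry, and the endocyclic Δ7 isomer F7 is converted to 15 by light-driven contra-thermodynamic positional olefin isomerisation ((Bu4N)4W10O32, Co(dmgH)2(py)Cl, 390 nm, MeCN). The electrophilic decatungstate abstracts a ring allylic hydrogen and the cobaloxime returns it to give the less substituted exocyclic olefin; the electron-poor enoate should not be engaged.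

Further compounds
F1 | step 7 | iodolactone: C19→C10β γ-lactone of 8 with 1α-iodide (4-iodo-6-oxabicyclo[3.2.1]octan-7-one core carrying the C5 side chain) | C[C@@]12CC[C@H](I)[C@@](C)(OC1=O)[C@H]2CC/C(C)=C/CCC(C)=O
F2 | step 7 | deiodinated C19→C10β γ-lactone | C[C@@]12CCC[C@@](C)(OC1=O)[C@H]2CC/C(C)=C/CCC(C)=O
F3 | step 7 | 8α-hydroxy-13-oxo-14,15-dinorlabdan-19-oic acid | O[C@]1(C)CC[C@@H]2[C@](C)(CCC[C@]2(C)C(=O)O)[C@H]1CCC(C)=O
F4 | step 4 | ent-aldehyde, (1R,2S)-1,3-dimethyl-2-[(3E)-3-methyl-7-oxooct-3-en-1-yl]cyclohex-3-ene-1-carbaldehyde | O=C[C@]1(C)CCC=C(C)[C@@H]1CC/C(C)=C/CCC(C)=O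
F5 | step 4 | ent-acid, (1R,2S)-1,3-dimethyl-2-[(3E)-3-methyl-7-oxooct-3-en-1-yl]cyclohex-3-ene-1-carboxylic acid | OC(=O)[C@]1(C)CCC=C(C)[C@@H]1CC/C(C)=C/CCC(C)=O
F6 | step 4 | 1-phenylethylammonium salt of acid 8 (configuration of the amine not encoded in the SMILES) | CC([NH3+])c1ccccc1.[O-]C(=O)[C@@]1(C)CCC=C(C)[C@H]1CC/C(C)=C/CCC(C)=O
F7 | step 9 | endocyclic Δ7 isomer of 15, 15-ethyl 19-methyl labda-7,13E-diene-15,19-dioate | CC1=CC[C@@H]2[C@](C)(CCC[C@]2(C)C(=O)OC)[C@H]1CC/C(C)=C/C(=O)OCC
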